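## Retrosynthetic overview

1. Target 18 ← acid-mediated bicyclo[3.2.1]octenedione → hydrobenzofuranone rearrangement of 17 (C1–C7 bond traded for an O–C bond); the dihydrofuran ring is formed last.
2. 17 ← O-methylation of diosphenol 16 ← enantioselective formal [5+2] union of quinone 15 (C6–C3 unit) with (E)-propenylarene 8 (C6–C3 unit); this sets the quaternary carbon and the methyl-bearing carbon.
3. 15 ← oxidative demethylation of 2-allyl-4,5-dimethoxyphenol 14 ← Claisen rearrangement ← 3,4-dimethoxyphenol 12 ← catechol 9.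
4. 8 ← dehydration of carbinol 7 ← EtMgBr addition to 3,4,5-trimethoxybenzaldehyde 6 ← syringaldehyde 5 ← p-cresol 1.
5. Ring order: both benzene rings are bought; one is oxidised to the quinone ring, the bridging five-membered carbocycle forms in the [5+2] step, and it is then exchanged for the dihydrofuran ring.

Assumption: the TiCl2(TADDOLate) made from (4R,5R)-TADDOL is taken to give the (1R,5R,6R,7R) adduct 16; the sense is checked on the first run and the (4S,5S)-diol is used if it proves opposite.

## Route

Step 1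
Reactants: 1 p-cresol (4-methylphenol)
Product: 4 3,5-dibromo-4-hydroxybenzaldehyde, via 2,6-dibromo-4-methylphenol 2 (not isolated), via 2,6-dibromo-4-(dibromomethyl)phenol 3 (not isolated)
Conditions: Br2 (4.1 equiv), o-dichlorobenzene, 35 °C then 160 °C; then H2O, 100 °C
Reagents that add atoms: bromine, BrBr; water, O
Why: Electrophilic aromatic bromination fills both positions ortho to the phenol, hot side-chain bromination then takes the para-methyl group to the gem-dibromide, and its hydrolysis gives the aldehyde (no stereocenter).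

Step 2
Reactants: 4 3,5-dibromo-4-hydroxybenzaldehyde
Product: 5 4-hydroxy-3,5-dimethoxybenzaldehyde (syringaldehyde)
Conditions: NaOMe (5 equiv), CuCl (10 mol %), DMF/MeOH, 115 °C; then aq. HCl
Reagents that add atoms: sodium methoxide, [Na+].[O-]C
Why: Copper-catalysed Ullmann-type methoxylation replaces both aryl bromides, while the phenoxide formed in the basic medium deactivates the aldehyde toward methoxide.

Step 3
Reactants: 5 4-hydroxy-3,5-dimethoxybenzaldehyde
Product: 6 3,4,5-trimethoxybenzaldehyde
Conditions: MeI (1.5 equiv), K2CO3, DMF, rt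
Reagents that add atoms: iodomethane, CI
Why: Williamson O-methylation of the only acidic OH.

Step 4
Reactants: 6 3,4,5-trimethoxybenzaldehyde
Product: 7 1-(3,4,5-trimethoxyphenyl)propan-1-ol (racemic)
Conditions: EtMgBr (1.2 equiv), THF, 0 °C; then H2O
Reagents that add atoms: ethylmagnesium bromide, CC[Mg]Br
Why: Grignard addition to the aldehyde; the carbinol center is formed racemic and is destroyed in step 5.

Step 5
Reactants: 7 1-(3,4,5-trimethoxyphenyl)propan-1-ol
Product: 8 (E)-1,2,3-trimethoxy-5-(prop-1-en-1-yl)benzene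
Conditions: TsOH·H2O (2 mol %), toluene, reflux (Dean–Stark), short contact time
Reagents that add atoms: none
Why: Acid-catalysed E1 dehydration through the benzylic cation gives the conjugated alkene under thermodynamic control, which favours the E isomer (about 95:5).

Step 6
Reactants: 9 catechol (benzene-1,2-diol)
Product: 10 1,2-dimethoxybenzene (veratrole)
Conditions: MeI (2.5 equiv), K2CO3, acetone, reflux
Reagents that add atoms: iodomethane, CI
Why: Double Williamson O-methylation.

Step 7
Reactants: 10 1,2-dimethoxybenzene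
Product: 11 4-bromo-1,2-dimethoxybenzene
Conditions: NBS (1.0 equiv), MeCN, 0 °C → rt
Reagents that add atoms: N-bromosuccinimide, O=C1CCC(=O)N1Br
Why: Electrophilic aromatic bromination goes para to one methoxy group, the only position that is both activated and unhindered.

Step 8
Reactants: 11 4-bromo-1,2-dimethoxybenzene
Product: 12 3,4-dimethoxyphenol
Conditions: Pd2(dba)3 (1 mol %), tBuXPhos (4 mol %), KOH (3 equiv), 1,4-dioxane/H2O, 100 °C; then aq. HCl
Reagents that add atoms: potassium hydroxide, [K+].[OH-]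
Why: Palladium-catalysed C–O coupling of the aryl bromide with hydroxide (Buchwald-type hydroxylation), the bulky biarylphosphine promoting C–O reductive elimination.

Step 9
Reactants: 12 3,4-dimethoxyphenol
Product: 13 4-(allyloxy)-1,2-dimethoxybenzene
Conditions: allyl bromide (1.2 equiv), K2CO3, acetone, reflux
Reagents that add atoms: allyl bromide, C=CCBr
Why: Williamson O-allylation of the phenol.

Step 10
Reactants: 13 4-(allyloxy)-1,2-dimethoxybenzene
Product: 14 2-allyl-4,5-dimethoxyphenol
Conditions: N,N-diethylaniline, 200 °C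
Reagents that add atoms: none
Why: Aromatic Claisen rearrangement ([3,3]-sigmatropic shift, then enolisation) delivers the allyl group to the free ortho carbon that is not flanked by a methoxy group.

Step 11
Reactants: 14 2-allyl-4,5-dimethoxyphenol
Product: 15 2-allyl-5-methoxy-1,4-benzoquinone
Conditions: PhI(OAc)2 (1.1 equiv), MeCN/H2O (2:1), 0 °C
Reagents that add atoms: water, O
Why: Hypervalent-iodine oxidation of a para-methoxyphenol: water adds at the methoxy-bearing para carbon and methanol is lost to give the para-quinone, the allyl group being inert.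

Step 12
Reactants: 15 2-allyl-5-methoxy-1,4-benzoquinone; 8 (E)-1,2,3-trimethoxy-5-(prop-1-en-1-yl)benzene
Product: 16 (1R,5R,6R,7R)-5-allyl-3-hydroxy-6-methyl-7-(3,4,5-trimethoxyphenyl)bicyclo[3.2.1]oct-3-ene-2,8-dione
Conditions: TiCl4/Ti(OiPr)4 (1:1, 1.2 equiv Ti), (4R,5R)-TADDOL (1.2 equiv), CH2Cl2, rt; then 15, −78 °C; then 8 (1.5 equiv), −78 → −30 °C; H2O; recrystallise
Reagents that add atoms: none
Why: Chiral-Lewis-acid-promoted formal [5+2] quinone–styrene cycloaddition in which TiCl2(TADDOLate) chelates the C4 carbonyl and 5-methoxy oxygen of 15, the styrene β-carbon adds to the allyl-bearing C2, the benzylic cation closes on C6 and chloride removes the O-methyl group; suprafacial addition of the E alkene with the aryl ring endo over the enedione gives exo-methyl and endo-aryl (trans), and the TADDOLate aryl groups shield one quinone face to set the absolute configuration of all four centers.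

Step 13
Reactants: 16 (1R,5R,6R,7R)-5-allyl-3-hydroxy-6-methyl-7-(3,4,5-trimethoxyphenyl)bicyclo[3.2.1]oct-3-ene-2,8-dione
Product: 17 (1R,5R,6R,7R)-5-allyl-3-methoxy-6-methyl-7-(3,4,5-trimethoxyphenyl)bicyclo[3.2.1]oct-3-ene-2,8-dione
Conditions: MeI (3 equiv), K2CO3, acetone, rt
Reagents that add atoms: iodomethane, CI
Why: O-alkylation of the acidic diosphenol (enol of the α-diketone); the bridgehead C1–H cannot enolise, so no stereocenter is touched.

Step 14
Reactants: 17 (1R,5R,6R,7R)-5-allyl-3-methoxy-6-methyl-7-(3,4,5-trimethoxyphenyl)bicyclo[3.2.1]oct-3-ene-2,8-dione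
Product: 18 (2S,3S,3aR)-3a-allyl-5-methoxy-3-methyl-2-(3,4,5-trimethoxyphenyl)-3,3a-dihydro-1-benzofuran-6(2H)-one
Conditions: TfOH (0.2 equiv), CH2Cl2, −20 → 0 °C
Reagents that add atoms: none
Why: Acid-mediated bicyclooctanoid → hydrobenzofuranoid rearrangement (heterolysis of the C1–C7 bond to a benzylic cation and the enol of the 1,3-dione, then capture by the C8 oxygen); C5 and C6 are untouched and become C3a (R, allyl cis to methyl) and C3 (S), and the reversible ring closure places the aryl group trans to the methyl group (2S).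

## Compound list

1 | p-cresol (4-methylphenol) | Cc1ccc(O)cc1 | starting material
2 | 2,6-dibromo-4-methylphenol | Cc1cc(Br)c(O)c(Br)c1 | intermediate (not isolated)
3 | 2,6-dibromo-4-(dibromomethyl)phenol | BrC(Br)c1cc(Br)c(O)c(Br)c1 | intermediate (not isolated)
4 | 3,5-dibromo-4-hydroxybenzaldehyde | O=Cc1cc(Br)c(O)c(Br)c1 | intermediate
5 | 4-hydroxy-3,5-dimethoxybenzaldehyde (syringaldehyde) | COc1cc(C=O)cc(OC)c1O | intermediate
6 | 3,4,5-trimethoxybenzaldehyde | COc1cc(C=O)cc(OC)c1OC | intermediate
7 | 1-(3,4,5-trimethoxyphenyl)propan-1-ol (racemic) | CCC(O)c1cc(OC)c(OC)c(OC)c1 | intermediate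
8 | (E)-1,2,3-trimethoxy-5-(prop-1-en-1-yl)benzene | C/C=C/c1cc(OC)c(OC)c(OC)c1 | intermediate
9 | catechol (benzene-1,2-diol) | Oc1ccccc1O | starting material
10 | 1,2-dimethoxybenzene (veratrole) | COc1ccccc1OC | intermediate
11 | 4-bromo-1,2-dimethoxybenzene | COc1ccc(Br)cc1OC | intermediate
12 | 3,4-dimethoxyphenol | COc1ccc(O)cc1OC | intermediate
13 | 4-(allyloxy)-1,2-dimethoxybenzene | C=CCOc1ccc(OC)c(OC)c1 | intermediate
14 | 2-allyl-4,5-dimethoxyphenol | C=CCc1cc(OC)c(OC)cc1O | intermediate
15 | 2-allyl-5-methoxy-1,4-benzoquinone | C=CCC1=CC(=O)C(OC)=CC1=O | intermediate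
16 | (1R,5R,6R,7R)-5-allyl-3-hydroxy-6-methyl-7-(3,4,5-trimethoxyphenyl)bicyclo[3.2.1]oct-3-ene-2,8-dione | C=CC[C@@]12C=C(O)C(=O)[C@@H](C1=O)[C@H](c1cc(OC)c(OC)c(OC)c1)[C@H]2C | intermediate
17 | (1R,5R,6R,7R)-5-allyl-3-methoxy-6-methyl-7-(3,4,5-trimethoxyphenyl)bicyclo[3.2.1]oct-3-ene-2,8-dione | C=CC[C@@]12C=C(OC)C(=O)[C@@H](C1=O)[C@H](c1cc(OC)c(OC)c(OC)c1)[C@H]2C | intermediate
18 | (2S,3S,3aR)-3a-allyl-5-methoxy-3-methyl-2-(3,4,5-trimethoxyphenyl)-3,3a-dihydro-1-benzofuran-6(2H)-one | C=CC[C@@]12C=C(OC)C(=O)C=C1O[C@H](c1cc(OC)c(OC)c(OC)c1)[C@H]2C | target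

## Step count and risks

Total step count: 14 (steps 1–5 give 8, steps 6–11 give 15, steps 12–14 join them and finish).
Longest linear sequence: 9 steps (steps 6–14, from catechol 9).

Steps most likely to fail:

Step 12 (enantioselective [5+2] union). The risks are the level and sense of asymmetric induction, and competition from the [2+2] cyclobutane adduct, which would lead into the wrong diastereomeric series. Fallback: set out again from 15 and 8 with the achiral promoter TiCl4/Ti(OiPr)4 (CH2Cl2, −78 °C) to make the racemic hydroxy-dione F1. Acylate its enol OH with (1S,4R)-camphanic chloride (Et3N, DMAP, CH2Cl2). Separate by crystallisation or chromatography the (1R,5R,6R,7R)-enol (1S,4R)-camphanate F2 from the (1S,5S,6S,7S)-enol (1S,4R)-camphanate F3. Brief methanolysis of F2 (K2CO3, MeOH, 0 °C) returns enantiopure material, and the route is rejoined at 16.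

Step 14 (acid rearrangement). The 3,4,5-trimethoxybenzyl cation forms less readily than a 4-alkoxybenzyl one, and the acid can also trigger allyl participation or migration. Fallback: change the order of events and rearrange before methylating. Set out from 16 and treat the free diosphenol with anhydrous TsOH in MeCN at 40 °C, where the neutral enol assists C1–C7 ionisation and no methyl enol ether is exposed to acid. This gives (2S,3S,3aR)-3a-allyl-5-hydroxy-3-methyl-2-(3,4,5-trimethoxyphenyl)-3,3a-dihydro-1-benzofuran-6(2H)-one F4. O-methylation of its single acidic OH (MeI, K2CO3, acetone) rejoins the route at 18.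

Step 5 (dehydration). Acid can dimerise the electron-rich styrene, and any Z isomer carried into step 12 would enter the 2-epi/3a-epi series. Fallback: set out from aldehyde 6 and build the E alkene directly by Julia–Kocienski olefination with 5-(ethylsulfonyl)-1-phenyl-1H-tetrazole (KN(SiMe3)2, DME, −60 °C → rt). This bypasses carbinol 7 and rejoins the route at 8; it makes no compound outside the list, entered below as none F0.

## Further compounds

F1 | step 12 | racemic 5-allyl-3-hydroxy-6-methyl-7-(3,4,5-trimethoxyphenyl)bicyclo[3.2.1]oct-3-ene-2,8-dione (1R,5R,6R,7R and 1S,5S,6S,7S) | C=CC[C@@]12C=C(O)C(=O)[C@@H](C1=O)[C@H](c1cc(OC)c(OC)c(OC)c1)[C@H]2C.C=CC[C@]12C=C(O)C(=O)[C@H](C1=O)[C@@H](c1cc(OC)c(OC)c(OC)c1)[C@@H]2C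
F2 | step 12 | (1R,5R,6R,7R)-5-allyl-6-methyl-2,8-dioxo-7-(3,4,5-trimethoxyphenyl)bicyclo[3.2.1]oct-3-en-3-yl (1S,4R)-camphanate | C=CC[C@@]12C=C(OC(=O)[C@@]34CC[C@@](C)(C(=O)O3)C4(C)C)C(=O)[C@@H](C1=O)[C@H](c1cc(OC)c(OC)c(OC)c1)[C@H]2C
F3 | step 12 | (1S,5S,6S,7S)-5-allyl-6-methyl-2,8-dioxo-7-(3,4,5-trimethoxyphenyl)bicyclo[3.2.1]oct-3-en-3-yl (1S,4R)-camphanate | C=CC[C@]12C=C(OC(=O)[C@@]34CC[C@@](C)(C(=O)O3)C4(C)C)C(=O)[C@H](C1=O)[C@@H](c1cc(OC)c(OC)c(OC)c1)[C@@H]2C
F4 | step 14 | (2S,3S,3aR)-3a-allyl-5-hydroxy-3-methyl-2-(3,4,5-trimethoxyphenyl)-3,3a-dihydro-1-benzofuran-6(2H)-one | C=CC[C@@]12C=C(O)C(=O)C=C1O[C@H](c1cc(OC)c(OC)c(OC)c1)[C@H]2C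
F0 | step 5 | none | none
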